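**Strategy.** Everything rests on tracing the cyclopentanol ring (C1–C5 of the spiro[4.5]decane core) back to a cyclobutanol. In the target the carbinol C1 sits beside the quaternary spiro carbon C5, which is bonded to the tertiary carbinol C6: the retron of an epoxy-cyclobutanol semipinacol shift. A carvone-derived cyclohexenyl cyclobutanol is epoxidised at its tetrasubstituted alkene (future C5=C6) and a Lewis acid shifts one cyclobutane bond to C5. This one operation expands four to five, creates the spiro centre and fixes the C6 carbinol. The ketone is then turned into a hydroxyl-directed cyclopentene epoxide, opened trans by acetylide, and the dienyl chain is attached last by Stille coupling.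

Key step: step 5

Remark on the chemistry: locants are those of the spiro[4.5]decane core (C1 carbinol, C2 dienyl-bearing carbon, C5 spiro, C6 methyl carbinol, C9 enal-bearing carbon, C10 hydroxypropyl-bearing carbon); compounds 1, 2, 8, 25, 26 and 30 are taken as purchased.

Step 1
Reactants: 1 (S)-(+)-carvone; 2 tert-butyl(3-iodopropoxy)dimethylsilane
Product: 4 (5S,6R)-6-[3-(tert-butyldimethylsilyloxy)propyl]-2-methyl-5-(prop-1-en-2-yl)cyclohex-2-en-1-one, via lithium dienolate 3 (not isolated)
Conditions: LiN(i-Pr)2, THF, −78 °C; then 2, DMPU, −78 to −20 °C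
Reagents that add atoms: tert-butyl(3-iodopropoxy)dimethylsilane (2), CC(C)(C)[Si](C)(C)OCCCI
Why: Kinetic deprotonation at C6 gives the cross-conjugated lithium dienolate, which is alkylated (SN2 enolate alkylation) anti to the neighbouring isopropenyl group, so the chain-bearing centre (future C10) is set trans to it, which is also the thermodynamically preferred epimer.

Step 2
Reactants: 4 alkylated carvone
Product: 6 (5S,6R)-6-[3-(tert-butyldimethylsilyloxy)propyl]-2-methyl-5-(prop-1-en-2-yl)cyclohex-1-en-1-yl trifluoromethanesulfonate, via lithium enolate 5 (not isolated)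
Conditions: LiBH(s-Bu)3, THF, −78 °C; then PhNTf2, −78 to 0 °C
Reagents that add atoms: N-phenylbis(trifluoromethanesulfonimide), O=S(=O)(N(c1ccccc1)S(=O)(=O)C(F)(F)F)C(F)(F)F
Why: Conjugate reduction of the enone by the hindered borohydride gives the tetrasubstituted lithium enolate regiospecifically and O-triflation locks the double bond between the future C5 and C6; no stereocentre is formed or touched.

Step 3
Reactants: 6 enol triflate
Product: 7 {(5S,6R)-6-[3-(tert-butyldimethylsilyloxy)propyl]-2-methyl-5-(prop-1-en-2-yl)cyclohex-1-en-1-yl}trimethylstannane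
Conditions: Me3SnSnMe3, Pd(PPh3)4 (5 mol %), LiCl, THF, 65 °C
Reagents that add atoms: hexamethylditin, C[Sn](C)(C)[Sn](C)(C)C
Why: Palladium-catalysed coupling of the enol triflate with the distannane (Stille-type stannylation: oxidative addition, transmetalation, reductive elimination) replaces triflate by tin at the same carbon, with LiCl assisting oxidative addition.

Step 4
Reactants: 7 alkenylstannane; 8 cyclobutanone
Product: 10 1-{(5S,6R)-6-[3-(tert-butyldimethylsilyloxy)propyl]-2-methyl-5-(prop-1-en-2-yl)cyclohex-1-en-1-yl}cyclobutan-1-ol, via alkenyllithium 9 (not isolated)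
Conditions: MeLi, THF, −78 to 0 °C; then CeCl3, −78 °C; then 8
Reagents that add atoms: cyclobutanone (8), O=C1CCC1
Why: Tin–lithium exchange gives the tetrasubstituted alkenyllithium, which as its organocerium derivative adds 1,2 to the strained ketone faster than it deprotonates it; the carbinol carbon is not stereogenic.

Step 5
Reactants: 10 cyclohexenyl cyclobutanol
Product: 12 (5R,6S,9S,10R)-10-[3-(tert-butyldimethylsilyloxy)propyl]-6-hydroxy-6-methyl-9-(prop-1-en-2-yl)spiro[4.5]decan-1-one, via epoxy cyclobutanol 11 (not isolated)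
Conditions: dimethyldioxirane (1.05 equiv), acetone/CH2Cl2, −40 °C; then BF3·OEt2 (0.3 equiv), CH2Cl2, −78 °C
Reagents that add atoms: dimethyldioxirane, CC1(C)OO1
Why: The dioxirane epoxidises only the electron-rich tetrasubstituted alkene, and BF3 then ionises the C5–O bond while the antiperiplanar C–C bond of the cyclobutanol migrates to C5 and the carbinol carbon becomes the ketone, a semipinacol rearrangement of a 2,3-epoxy alcohol driven by release of cyclobutane strain. No ring is closed by cyclisation: the five-membered ring arises from the four-membered one by a 1,2-alkyl shift (expansion by one carbon) and the six-membered ring stays intact. C5 is formed with inversion at the epoxide carbon, so the migrating CH2 ends anti and the new carbonyl carbon C1 syn to the C6 oxygen, which is retained as the tertiary alcohol; both centres therefore follow from the face of epoxidation. That face is set by the substrate: allylic 1,2-strain with the cyclobutyl carbinol forces the chain at the future C10 pseudoaxial, the trans isopropenyl group at the future C9 is then axial on the opposite face and 1,3 to C5, where it should shield the alkene more effectively than the pseudoaxial CH2 does, so oxygen should enter syn to the chain. Cleavage of C5–O rather than C6–O is secured by the assistance of the strained migrating bond, and chemoselectivity by the low reactivity of the 1,1-disubstituted isopropenyl alkene toward the dioxirane.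

Step 6
Reactants: 12 spiro hydroxy ketone
Product: 14 2-{(5R,6S,9S,10R)-10-[3-(tert-butyldimethylsilyloxy)propyl]-6-hydroxy-6-methyl-1-oxospiro[4.5]decan-9-yl}prop-2-enal, via allylic alcohol 13 (not isolated)
Conditions: SeO2 (0.3 equiv), t-BuOOH, CH2Cl2, 0 °C to rt; filtration; then MnO2, CH2Cl2, rt
Reagents that add atoms: tert-butyl hydroperoxide, CC(C)(C)OO
Why: Selenium dioxide oxidises the isopropenyl methyl group (ene reaction, then [2,3]-sigmatropic shift; the ring C–H at C9 lies in the alkene plane and is not abstracted) and MnO2 takes the primary allylic alcohol to the aldehyde without touching the tertiary alcohol or the hindered ketone.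

Step 7
Reactants: 14 α-methylene aldehyde
Product: 15 (2Z)-2-{(5R,6S,10R)-10-[3-(tert-butyldimethylsilyloxy)propyl]-6-hydroxy-6-methyl-1-oxospiro[4.5]decan-9-ylidene}propanal
Conditions: RhH(CO)(PPh3)3 (5 mol %), toluene, 70 °C
Reagents that add atoms: none
Why: The rhodium hydride adds to the unhindered methylene of the α-substituted acrolein and β-hydride elimination toward C9 moves the double bond into the tetrasubstituted, still conjugated position (metal-hydride isomerisation of an α-methylene carbonyl compound), which removes the C9 stereocentre; the Z isomer, with the small formyl group rather than the methyl group facing the chain at C10 (allylic 1,3-strain), should prevail.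

Step 8
Reactants: 15 enal
Product: 16 (9Z)-10-[3-(tert-butyldimethylsilyloxy)propyl]-9-[1-(1,3-dioxolan-2-yl)ethylidene]-6-hydroxy-6-methylspiro[4.5]decan-1-one (C5, C6, C10 as in 15)
Conditions: (Me3SiOCH2)2, Me3SiOTf (5 mol %), CH2Cl2, −78 °C; aqueous NaHCO3
Reagents that add atoms: 1,2-bis(trimethylsilyloxy)ethane, C[Si](C)(C)OCCO[Si](C)(C)C
Why: Acetalisation under Noyori conditions masks the formyl group for the organolithium and aluminium hydride steps; at −78 °C the aldehyde reacts far faster than the neopentyl cyclopentanone and the conjugated double bond does not migrate.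

Step 9
Reactants: 16 keto acetal
Product: 17 2,4,6-triisopropylbenzenesulfonylhydrazone of 16 (C=N at C1)
Conditions: 2,4,6-(i-Pr)3C6H2SO2NHNH2, AcOH (cat.), THF, rt
Reagents that add atoms: 2,4,6-triisopropylbenzenesulfonyl hydrazide, CC(C)c1cc(C(C)C)c(S(=O)(=O)NN)c(C(C)C)c1
Why: Condensation of the remaining ketone with the arenesulfonyl hydrazide gives the hydrazone needed for the Shapiro reaction; acetal, silyl ether and tertiary alcohol are stable to these almost neutral conditions.

Step 10
Reactants: 17 sulfonylhydrazone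
Product: 19 (9Z)-10-[3-(tert-butyldimethylsilyloxy)propyl]-9-[1-(1,3-dioxolan-2-yl)ethylidene]-6-methylspiro[4.5]dec-1-en-6-ol (C5, C6, C10 as in 16), via alkenyllithium 18 (not isolated)
Conditions: n-BuLi (3.3 equiv), THF, −78 to 0 °C; then H2O
Reagents that add atoms: none
Why: Shapiro reaction: the hydrazone dianion loses arenesulfinate and N2 to give the alkenyllithium, which is protonated; only C2 carries α-hydrogens, so the C1=C2 double bond forms regiospecifically.

Step 11
Reactants: 19 spiro cyclopentene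
Product: 20 1,2-epoxide of 19 with the oxirane oxygen on the face of the five-membered ring that carries C6
Conditions: VO(acac)2 (5 mol %), t-BuOOH, CH2Cl2, 0 °C to rt
Reagents that add atoms: tert-butyl hydroperoxide, CC(C)(C)OO
Why: Hydroxyl-directed epoxidation: the vanadate ester of the tertiary C6 hydroxyl, homoallylic to C1=C2, delivers oxygen to the cyclopentene face that carries C6, which sets the C1 oxygen configuration; the tetrasubstituted alkene has no hydroxyl within reach and stays intact.

Step 12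
Reactants: 20 epoxide
Product: 21 (1S,2S,5S,6S,10R,9Z)-10-[3-(tert-butyldimethylsilyloxy)propyl]-9-[1-(1,3-dioxolan-2-yl)ethylidene]-2-ethynyl-6-methylspiro[4.5]decane-1,6-diol
Conditions: LiC≡CH·H2NCH2CH2NH2, DMSO, rt
Reagents that add atoms: lithium acetylide ethylenediamine complex, [Li]C#C.NCCN
Why: The acetylide opens the epoxide by SN2 attack at C2, the carbon remote from the quaternary spiro centre, with inversion, so the ethynyl group ends trans to the C1 hydroxyl and both stereocentres of the cyclopentane are fixed.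

Step 13
Reactants: 21 alkynyl diol
Product: 23 (1S,2R,5S,6S,10R,9Z)-10-[3-(tert-butyldimethylsilyloxy)propyl]-9-[1-(1,3-dioxolan-2-yl)ethylidene]-2-(1-iodoethenyl)-6-methylspiro[4.5]decane-1,6-diol, via alkenylalane 22 (not isolated)
Conditions: i-Bu2AlH (4.5 equiv), NiCl2(dppp) (3 mol %), THF, 0 °C to rt; then N-iodosuccinimide, −20 °C
Reagents that add atoms: N-iodosuccinimide, O=C1CCC(=O)N1I
Why: Nickel-catalysed hydroalumination with the dppp ligand places aluminium on the internal alkyne carbon (α-selective syn addition) and iodinolysis with retention gives the 2-iodo-1-alkene; the hydroxyls are carried as aluminium alkoxides and the acetal, silyl ether and alkenes do not react.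

Step 14
Reactants: 23 protected vinyl iodide
Product: 24 (2Z)-2-[(1S,2R,5S,6S,10R)-1,6-dihydroxy-10-(3-hydroxypropyl)-2-(1-iodoethenyl)-6-methylspiro[4.5]decan-9-ylidene]propanal
Conditions: HCl (1 M aq.), THF, rt
Reagents that add atoms: water, O
Why: Aqueous acid hydrolyses the dioxolane back to the conjugated aldehyde and removes the primary silyl ether in the same operation; the vinyl iodide, the tertiary alcohol and the stereocentres are not affected.

Step 15
Reactants: 25 prop-2-yn-1-ol; 26 5-bromo-2-methylpent-2-ene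
Product: 29 (Z)-2-(iodomethylidene)-6-methylhept-5-en-1-ol, via Grignard reagent 27 (not isolated), via alkenylmagnesium chelate 28 (not isolated)
Conditions: Mg, THF, rt (26 gives 27, 2.5 equiv); then 25, CuI (10 mol %), THF, −10 °C to rt; then I2, −78 to 0 °C
Reagents that add atoms: 4-methylpent-3-enylmagnesium bromide (27), CC(C)=CCC[Mg]Br; iodine, II
Why: Copper-catalysed carbomagnesiation of the propargylic alkoxide (anti addition) puts the new carbon on C2 and magnesium on C3 in a five-membered chelate, and iodinolysis with retention gives the Z-iodoalkene with iodine cis to the hydroxymethyl group.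

Step 16
Reactants: 29 iodo alcohol; 30 (E)-1,2-bis(tributylstannyl)ethene
Product: 31 (2Z)-6-methyl-2-[(2E)-3-(tributylstannyl)prop-2-en-1-ylidene]hept-5-en-1-ol
Conditions: 30 (2 equiv), PdCl2(MeCN)2 (5 mol %), DMF, rt
Reagents that add atoms: (E)-1,2-bis(tributylstannyl)ethene (30), CCCC[Sn](CCCC)(CCCC)/C=C/[Sn](CCCC)(CCCC)CCCC
Why: Stille coupling of the alkenyl iodide with one tin terminus of the distannane, used in excess, proceeds with retention at both double bonds and leaves the (1E,3Z)-dienylstannane.

Step 17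
Reactants: 24 vinyl iodide; 31 dienylstannane
Product: 32 CNP0249558.1, (2Z)-2-[(1S,2S,5S,6S,10R)-1,6-dihydroxy-10-(3-hydroxypropyl)-2-[(3E,5Z)-6-(hydroxymethyl)-10-methylundeca-1,3,5,9-tetraen-2-yl]-6-methylspiro[4.5]decan-9-ylidene]propanal
Conditions: Pd2(dba)3 (5 mol %), AsPh3 (20 mol %), CuI (10 mol %), NMP, rt
Reagents that add atoms: dienylstannane (31), CCCC[Sn](CCCC)(CCCC)/C=C/C=C(\CO)CCC=C(C)C
Why: Stille coupling of the 2-iodo-1-alkene with the dienylstannane, accelerated by AsPh3 and CuI, forms the C(sp2)–C(sp2) bond with retention of every alkene geometry and tolerates the free hydroxyls and the enal.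

**Compound list**

1 | (S)-(+)-carvone, (5S)-2-methyl-5-(prop-1-en-2-yl)cyclohex-2-en-1-one | O=C1C[C@@H](C(C)=C)CC=C1C | starting material
2 | tert-butyl(3-iodopropoxy)dimethylsilane | CC(C)(C)[Si](C)(C)OCCCI | starting material
3 | lithium dienolate of 1 (deprotonated at C6) | [Li]OC1=C[C@@H](C(C)=C)CC=C1C | intermediate
4 | (5S,6R)-6-[3-(tert-butyldimethylsilyloxy)propyl]-2-methyl-5-(prop-1-en-2-yl)cyclohex-2-en-1-one | O=C1[C@H](CCCO[Si](C)(C)C(C)(C)C)[C@@H](C(C)=C)CC=C1C | intermediate
5 | lithium (5S,6R)-6-[3-(tert-butyldimethylsilyloxy)propyl]-2-methyl-5-(prop-1-en-2-yl)cyclohex-1-en-1-olate | CC1=C(O[Li])[C@H](CCCO[Si](C)(C)C(C)(C)C)[C@@H](C(C)=C)CC1 | intermediate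
6 | (5S,6R)-6-[3-(tert-butyldimethylsilyloxy)propyl]-2-methyl-5-(prop-1-en-2-yl)cyclohex-1-en-1-yl trifluoromethanesulfonate | CC1=C(OS(=O)(=O)C(F)(F)F)[C@H](CCCO[Si](C)(C)C(C)(C)C)[C@@H](C(C)=C)CC1 | intermediate
7 | {(5S,6R)-6-[3-(tert-butyldimethylsilyloxy)propyl]-2-methyl-5-(prop-1-en-2-yl)cyclohex-1-en-1-yl}trimethylstannane | CC1=C([Sn](C)(C)C)[C@H](CCCO[Si](C)(C)C(C)(C)C)[C@@H](C(C)=C)CC1 | intermediate
8 | cyclobutanone | O=C1CCC1 | starting material
9 | {(5S,6R)-6-[3-(tert-butyldimethylsilyloxy)propyl]-2-methyl-5-(prop-1-en-2-yl)cyclohex-1-en-1-yl}lithium | CC1=C([Li])[C@H](CCCO[Si](C)(C)C(C)(C)C)[C@@H](C(C)=C)CC1 | intermediate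
10 | 1-{(5S,6R)-6-[3-(tert-butyldimethylsilyloxy)propyl]-2-methyl-5-(prop-1-en-2-yl)cyclohex-1-en-1-yl}cyclobutan-1-ol | CC1=C(C2(O)CCC2)[C@H](CCCO[Si](C)(C)C(C)(C)C)[C@@H](C(C)=C)CC1 | intermediate
11 | epoxide of 10 at the ring alkene, oxirane oxygen cis to the silyloxypropyl chain and trans to isopropenyl | C[C@@]12O[C@]1(C1(O)CCC1)[C@H](CCCO[Si](C)(C)C(C)(C)C)[C@@H](C(C)=C)CC2 | intermediate
12 | (5R,6S,9S,10R)-10-[3-(tert-butyldimethylsilyloxy)propyl]-6-hydroxy-6-methyl-9-(prop-1-en-2-yl)spiro[4.5]decan-1-one | O=C1CCC[C@]12[C@H](CCCO[Si](C)(C)C(C)(C)C)[C@@H](C(C)=C)CC[C@]2(C)O | intermediate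
13 | (5R,6S,9S,10R)-10-[3-(tert-butyldimethylsilyloxy)propyl]-6-hydroxy-9-(3-hydroxyprop-1-en-2-yl)-6-methylspiro[4.5]decan-1-one | O=C1CCC[C@]12[C@H](CCCO[Si](C)(C)C(C)(C)C)[C@@H](C(=C)CO)CC[C@]2(C)O | intermediate
14 | 2-{(5R,6S,9S,10R)-10-[3-(tert-butyldimethylsilyloxy)propyl]-6-hydroxy-6-methyl-1-oxospiro[4.5]decan-9-yl}prop-2-enal | O=C1CCC[C@]12[C@H](CCCO[Si](C)(C)C(C)(C)C)[C@@H](C(=C)C=O)CC[C@]2(C)O | intermediate
15 | (2Z)-2-{(5R,6S,10R)-10-[3-(tert-butyldimethylsilyloxy)propyl]-6-hydroxy-6-methyl-1-oxospiro[4.5]decan-9-ylidene}propanal | O=C1CCC[C@]12[C@H](CCCO[Si](C)(C)C(C)(C)C)/C(=C(/C)C=O)CC[C@]2(C)O | intermediate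
16 | (5R,6S,10R,9Z)-10-[3-(tert-butyldimethylsilyloxy)propyl]-9-[1-(1,3-dioxolan-2-yl)ethylidene]-6-hydroxy-6-methylspiro[4.5]decan-1-one | O=C1CCC[C@]12[C@H](CCCO[Si](C)(C)C(C)(C)C)/C(=C(/C)C3OCCO3)CC[C@]2(C)O | intermediate
17 | 2,4,6-triisopropylbenzenesulfonylhydrazone of 16 at C1 | CC(C)c1cc(C(C)C)c(S(=O)(=O)NN=C2CCC[C@]23[C@H](CCCO[Si](C)(C)C(C)(C)C)/C(=C(/C)C4OCCO4)CC[C@]3(C)O)c(C(C)C)c1 | intermediate
18 | 1-lithio derivative of 19 as its lithium C6 alkoxide | [Li]C1=CCC[C@]12[C@H](CCCO[Si](C)(C)C(C)(C)C)/C(=C(/C)C3OCCO3)CC[C@]2(C)O[Li] | intermediate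
19 | (9Z)-10-[3-(tert-butyldimethylsilyloxy)propyl]-9-[1-(1,3-dioxolan-2-yl)ethylidene]-6-methylspiro[4.5]dec-1-en-6-ol, C5, C6 and C10 as in 16 | C1=CCC[C@]12[C@H](CCCO[Si](C)(C)C(C)(C)C)/C(=C(/C)C3OCCO3)CC[C@]2(C)O | intermediate
20 | 1,2-epoxide of 19, oxirane oxygen on the cyclopentane face that carries C6 | O1[C@H]2CC[C@]3([C@H](CCCO[Si](C)(C)C(C)(C)C)/C(=C(/C)C4OCCO4)CC[C@]3(C)O)[C@@H]12 | intermediate
21 | (1S,2S,5S,6S,10R,9Z)-10-[3-(tert-butyldimethylsilyloxy)propyl]-9-[1-(1,3-dioxolan-2-yl)ethylidene]-2-ethynyl-6-methylspiro[4.5]decane-1,6-diol | C#C[C@@H]1CC[C@]2([C@H](CCCO[Si](C)(C)C(C)(C)C)/C(=C(/C)C3OCCO3)CC[C@]2(C)O)[C@H]1O | intermediate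
22 | 2-[1-(diisobutylalumanyl)ethenyl] analogue of 21 with both hydroxyls as diisobutylaluminium alkoxides | C=C([Al](CC(C)C)CC(C)C)[C@@H]1CC[C@]2([C@H](CCCO[Si](C)(C)C(C)(C)C)/C(=C(/C)C3OCCO3)CC[C@]2(C)O[Al](CC(C)C)CC(C)C)[C@H]1O[Al](CC(C)C)CC(C)C | intermediate
23 | (1S,2R,5S,6S,10R,9Z)-10-[3-(tert-butyldimethylsilyloxy)propyl]-9-[1-(1,3-dioxolan-2-yl)ethylidene]-2-(1-iodoethenyl)-6-methylspiro[4.5]decane-1,6-diol | C=C(I)[C@@H]1CC[C@]2([C@H](CCCO[Si](C)(C)C(C)(C)C)/C(=C(/C)C3OCCO3)CC[C@]2(C)O)[C@H]1O | intermediate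
24 | (2Z)-2-[(1S,2R,5S,6S,10R)-1,6-dihydroxy-10-(3-hydroxypropyl)-2-(1-iodoethenyl)-6-methylspiro[4.5]decan-9-ylidene]propanal | C=C(I)[C@@H]1CC[C@]2([C@H](CCCO)/C(=C(/C)C=O)CC[C@]2(C)O)[C@H]1O | intermediate
25 | prop-2-yn-1-ol | C#CCO | starting material
26 | 5-bromo-2-methylpent-2-ene | CC(C)=CCCBr | starting material
27 | 4-methylpent-3-enylmagnesium bromide | CC(C)=CCC[Mg]Br | intermediate
28 | (Z)-alkenylmagnesium chelate, bromomagnesium alkoxide of 2-[(bromomagnesio)methylidene]-6-methylhept-5-en-1-ol | Br[Mg]/C=C(\CO[Mg]Br)CCC=C(C)C | intermediate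
29 | (Z)-2-(iodomethylidene)-6-methylhept-5-en-1-ol | I/C=C(\CO)CCC=C(C)C | intermediate
30 | (E)-1,2-bis(tributylstannyl)ethene | CCCC[Sn](CCCC)(CCCC)/C=C/[Sn](CCCC)(CCCC)CCCC | starting material
31 | (2Z)-6-methyl-2-[(2E)-3-(tributylstannyl)prop-2-en-1-ylidene]hept-5-en-1-ol | CCCC[Sn](CCCC)(CCCC)/C=C/C=C(\CO)CCC=C(C)C | intermediate
32 | CNP0249558.1, (2Z)-2-[(1S,2S,5S,6S,10R)-1,6-dihydroxy-10-(3-hydroxypropyl)-2-[(3E,5Z)-6-(hydroxymethyl)-10-methylundeca-1,3,5,9-tetraen-2-yl]-6-methylspiro[4.5]decan-9-ylidene]propanal | C=C(/C=C/C=C(\CO)CCC=C(C)C)[C@@H]1CC[C@]2([C@H](CCCO)/C(=C(/C)C=O)CC[C@]2(C)O)[C@H]1O | target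

**Step count.** Total: 17 steps. Longest linear sequence: 15 steps (steps 1 to 14, then step 17); steps 15 and 16 build the side chain.

**Steps most likely to fail**

1. Step 5. The epoxidation may show poor facial selectivity (oxygen entering on the isopropenyl face), or the epoxide may ionise at the methyl-bearing carbon; either would give the wrong C5/C6 diastereomer or no ring expansion. The fallback uses a temporary directing hydroxyl, sets out from 1 and returns at 12. The dienolate 3 would be added to 3-(tert-butyldimethylsilyloxy)propanal and the aldolate silylated in the flask with Et3SiCl to give the β-triethylsilyloxy ketone F1 (carbinol epimers, both usable). Conjugate reduction and triflation as in step 2 would give the enol triflate F2, stannylation as in step 3 the alkenylstannane F3, and tin–lithium exchange with cerium-mediated addition to 8 the cyclobutanol F4. PPTS in MeOH would remove only the triethylsilyl group to leave the diol F5, whose side-chain hydroxyl sits on the required face one carbon from the ring. VO(acac)2 with t-BuOOH should then deliver oxygen from a vanadate held by that homoallylic hydroxyl (and the cyclobutanol oxygen) to give the epoxide F6, which BF3·OEt2 would rearrange without isolation to the spiro hydroxy ketone F7. The auxiliary hydroxyl would be removed by Barton–McCombie deoxygenation, via the imidazolyl thiocarbonate F8 (1,1'-thiocarbonyldiimidazole) and Bu3SnH/AIBN, which returns 12.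

2. Step 7. The double-bond migration may stop short, the aldehyde may be decarbonylated by rhodium, or the E isomer may form. The fallback sets out from 14 and returns at 15. Conjugate reduction of 14 with [CuH(PPh3)]6 in the presence of t-BuMe2SiCl would give the silyl enol ether F9. DDQ with 2,6-lutidine should then abstract hydride from the tertiary allylic C9–H, a better cation precursor than the methyl group, and loss of the silyl group gives 15. Any E isomer would be equilibrated with a catalytic amount of pyrrolidinium acetate.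

3. Step 13. Regiocontrol of the hydroalumination may be lost (aluminium on the terminal carbon, giving the linear iodoalkene), or the excess aluminium hydride may cleave the dioxolane. The fallback sets out from 20 and returns at 23. The epoxide 20 would be opened at C2 with [1-(trimethylsilyl)ethenyl]magnesium bromide and CuI (10 mol %) to give the vinylsilane F10, in which silicon marks the internal carbon. Iododesilylation with N-iodosuccinimide in MeCN/ClCH2CN at 0 °C would then give 23; the acetal-bearing tetrasubstituted alkene is deactivated toward the iodonium source.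

Further compounds
F1 | step 5 | (5S,6S)-6-[3-(tert-butyldimethylsilyloxy)-1-(triethylsilyloxy)propyl]-2-methyl-5-(prop-1-en-2-yl)cyclohex-2-en-1-one, carbinol epimers | O=C1[C@H](C(O[Si](CC)(CC)CC)CCO[Si](C)(C)C(C)(C)C)[C@@H](C(C)=C)CC=C1C
F2 | step 5 | enol triflate of F1 (analogue of 6) | CC1=C(OS(=O)(=O)C(F)(F)F)[C@H](C(O[Si](CC)(CC)CC)CCO[Si](C)(C)C(C)(C)C)[C@@H](C(C)=C)CC1
F3 | step 5 | alkenyltrimethylstannane from F2 (analogue of 7) | CC1=C([Sn](C)(C)C)[C@H](C(O[Si](CC)(CC)CC)CCO[Si](C)(C)C(C)(C)C)[C@@H](C(C)=C)CC1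
F4 | step 5 | cyclobutanol from F3 and 8 (analogue of 10) | CC1=C(C2(O)CCC2)[C@H](C(O[Si](CC)(CC)CC)CCO[Si](C)(C)C(C)(C)C)[C@@H](C(C)=C)CC1
F5 | step 5 | diol from F4 with free side-chain carbinol | CC1=C(C2(O)CCC2)[C@H](C(O)CCO[Si](C)(C)C(C)(C)C)[C@@H](C(C)=C)CC1
F6 | step 5 | epoxide of F5, oxirane oxygen cis to the side chain | C[C@@]12O[C@]1(C1(O)CCC1)[C@H](C(O)CCO[Si](C)(C)C(C)(C)C)[C@@H](C(C)=C)CC2
F7 | step 5 | spiro hydroxy ketone, 1'-hydroxy analogue of 12 in the C10 chain | O=C1CCC[C@]12[C@H](C(O)CCO[Si](C)(C)C(C)(C)C)[C@@H](C(C)=C)CC[C@]2(C)O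
F8 | step 5 | O-(imidazol-1-ylthiocarbonyl) derivative of F7 at the side-chain carbinol | O=C1CCC[C@]12[C@H](C(OC(=S)n3ccnc3)CCO[Si](C)(C)C(C)(C)C)[C@@H](C(C)=C)CC[C@]2(C)O
F9 | step 7 | tert-butyldimethylsilyl enol ether of the saturated aldehyde from 14 | O=C1CCC[C@]12[C@H](CCCO[Si](C)(C)C(C)(C)C)[C@@H](C(C)=CO[Si](C)(C)C(C)(C)C)CC[C@]2(C)O
F10 | step 13 | 2-[1-(trimethylsilyl)ethenyl] analogue of 23 | C=C([Si](C)(C)C)[C@@H]1CC[C@]2([C@H](CCCO[Si](C)(C)C(C)(C)C)/C(=C(/C)C3OCCO3)CC[C@]2(C)O)[C@H]1O
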